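**Strategy.** The flavone is cut at the C4–C4a bond. Ring C is closed last by intramolecular Friedel–Crafts acylation of ring A: the activated carboxyl group of a 3-aryloxy-2-benzyloxy-3-phenylacrylic acid attacks C4a, the only unsubstituted carbon ortho to O1, because the other ortho carbon, C8, already carries the 1-arylallyl chain. One operation therefore delivers the whole protected flavonol. The precursor is the aryl vinyl ether 16 of a ring A phenol whose side-chain stereocentre at C8 is set beforehand by Mitsunobu inversion, Z-selective semihydrogenation, aromatic Claisen chirality transfer and ethenolysis; the acrylate arm is attached by vinylic substitution on an enol triflate.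

Key step: step 11

Remark on the chemistry: the diarylmethine carbon keeps one spatial arrangement from 9 to 20 and is R throughout. In the dearomatised intermediate 8 the same arrangement is formally S, because the ring carbon drops in CIP rank. The R target requires (R)-but-3-yn-2-ol, since inversion followed by rearrangement of the Z-alkene leads to R.

**Step 1**
Reactants: 1 4-iodo-2-methoxyphenol
Product: 2 1-(benzyloxy)-4-iodo-2-methoxybenzene
Conditions: BnBr, K2CO3, DMF, rt
Reagents that add atoms: benzyl bromide, BrCc1ccccc1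
Why: Williamson etherification of the phenoxide with a reactive benzylic halide, which masks the phenol for the Mitsunobu step.

**Step 2**
Reactants: 2 1-(benzyloxy)-4-iodo-2-methoxybenzene; 3 (R)-but-3-yn-2-ol
Product: 4 (R)-4-[4-(benzyloxy)-3-methoxyphenyl]but-3-yn-2-ol
Conditions: Pd(PPh3)2Cl2 (2 mol%), CuI (4 mol%), Et3N, THF, rt
Reagents that add atoms: none
Why: Sonogashira coupling of an aryl iodide with a terminal alkyne proceeds at room temperature and does not touch the carbinol stereocentre.

**Step 3**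
Reactants: 4 (R)-4-[4-(benzyloxy)-3-methoxyphenyl]but-3-yn-2-ol; 5 3,5-bis(benzyloxy)phenol
Product: 6 1,3-bis(benzyloxy)-5-({(2S)-4-[4-(benzyloxy)-3-methoxyphenyl]but-3-yn-2-yl}oxy)benzene
Conditions: PPh3, DIAD, toluene, 0 °C to rt
Reagents that add atoms: none
Why: Mitsunobu etherification, in which the phenoxide displaces the alkoxyphosphonium group by SN2 and inverts the carbinol carbon from R to S; the propargylic (not allylic) position avoids SN2′ attack and ionisation.

**Step 4**
Reactants: 6 1,3-bis(benzyloxy)-5-({(2S)-4-[4-(benzyloxy)-3-methoxyphenyl]but-3-yn-2-yl}oxy)benzene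
Product: 7 1,3-bis(benzyloxy)-5-({(2S,3Z)-4-[4-(benzyloxy)-3-methoxyphenyl]but-3-en-2-yl}oxy)benzene
Conditions: H2 (1 atm), Pd/CaCO3 poisoned with Pb(OAc)2 (Lindlar catalyst), quinoline, EtOAc, rt
Reagents that add atoms: none
Why: Lindlar semihydrogenation adds hydrogen syn on the poisoned surface and should stop at the Z-alkene, leaving benzyl ethers, the aryl ether and the stereocentre alone.

**Step 5**
Reactants: 7 1,3-bis(benzyloxy)-5-({(2S,3Z)-4-[4-(benzyloxy)-3-methoxyphenyl]but-3-en-2-yl}oxy)benzene
Product: 9 3,5-bis(benzyloxy)-2-{(1R,2E)-1-[4-(benzyloxy)-3-methoxyphenyl]but-2-en-1-yl}phenol, via ortho-dienone 8 (not isolated)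
Conditions: N,N-diethylaniline, 170 °C, argon
Reagents that add atoms: none
Why: Aromatic Claisen rearrangement, a suprafacial [3,3] shift with 1,3-chirality transfer: the C–O bond breaks and the C–C bond forms on the same face of the allyl unit, and the methyl group is forced outward because an inward methyl would collide with the Z-aryl group (allylic 1,3-strain), so the (S,Z)-ether should give the E-propenyl group and the R diarylmethine carbon; dienone 8 (chair-like transition state) enolises to the phenol, the two ortho carbons are equivalent, and the amine solvent buffers traces of acid that could ionise the ether.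

**Step 6**
Reactants: 9 3,5-bis(benzyloxy)-2-{(1R,2E)-1-[4-(benzyloxy)-3-methoxyphenyl]but-2-en-1-yl}phenol
Product: 10 3,5-bis(benzyloxy)-2-{(1R)-1-[4-(benzyloxy)-3-methoxyphenyl]prop-2-en-1-yl}phenol
Conditions: ethylene (5 bar), second-generation Hoveyda–Grubbs catalyst RuCl2(H2IMes)(=CH-C6H4-2-OiPr) (5 mol%), 1,4-benzoquinone (10 mol%), toluene, 40 °C
Reagents that add atoms: ethylene, C=C
Why: Ethenolysis (olefin cross-metathesis with ethylene) exchanges the ethylidene end for a methylene group without touching the adjacent stereocentre, and the quinone intercepts Ru–H species that could move the double bond into conjugation.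

**Step 7**
Reactants: 11 methyl 2-(benzyloxy)acetate; 12 benzoyl chloride
Product: 13 methyl 2-(benzyloxy)-3-oxo-3-phenylpropanoate (racemic)
Conditions: LiN(SiMe3)2 (2.1 equiv), THF, −78 °C; then 12, −78 to 0 °C; aq. NH4Cl
Reagents that add atoms: none
Why: Crossed Claisen-type C-acylation of the lithium ester enolate with an acid chloride, the second equivalent of base removing the acidic proton of the β-keto ester as it forms.

**Step 8**
Reactants: 13 methyl 2-(benzyloxy)-3-oxo-3-phenylpropanoate
Product: 14 methyl (E)-2-(benzyloxy)-3-phenyl-3-{[(trifluoromethyl)sulfonyl]oxy}prop-2-enoate (triflate cis to the ester)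
Conditions: Tf2O, aq. LiOH, toluene, 5 °C
Reagents that add atoms: trifluoromethanesulfonic anhydride, O=S(=O)(OS(=O)(=O)C(F)(F)F)C(F)(F)F
Why: O-sulfonylation of the chelated lithium enolate of a β-keto ester, in which lithium bridges the enolate oxygen and the ester carbonyl, so the triflate should end up cis to the ester.

**Step 9**
Reactants: 10 3,5-bis(benzyloxy)-2-{(1R)-1-[4-(benzyloxy)-3-methoxyphenyl]prop-2-en-1-yl}phenol; 14 methyl (E)-2-(benzyloxy)-3-phenyl-3-{[(trifluoromethyl)sulfonyl]oxy}prop-2-enoate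
Product: 15 methyl (E)-3-(3,5-bis(benzyloxy)-2-{(1R)-1-[4-(benzyloxy)-3-methoxyphenyl]prop-2-en-1-yl}phenoxy)-2-(benzyloxy)-3-phenylprop-2-enoate
Conditions: Cs2CO3, MeCN, rt to 45 °C
Reagents that add atoms: none
Why: Nucleophilic vinylic substitution by addition–elimination (a vinylogous acyl substitution): the cesium phenoxide of 10 adds to the β-carbon of the β-triflyloxy acrylate and the ester enolate expels triflate faster than it rotates, so the aryloxy group should take the place of the triflate, cis to the ester.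

**Step 10**
Reactants: 15 methyl (E)-3-(3,5-bis(benzyloxy)-2-{(1R)-1-[4-(benzyloxy)-3-methoxyphenyl]prop-2-en-1-yl}phenoxy)-2-(benzyloxy)-3-phenylprop-2-enoate
Product: 16 (E)-3-(3,5-bis(benzyloxy)-2-{(1R)-1-[4-(benzyloxy)-3-methoxyphenyl]prop-2-en-1-yl}phenoxy)-2-(benzyloxy)-3-phenylprop-2-enoic acid (aryloxy cis to carboxyl)
Conditions: LiOH·H2O, THF/H2O, 45 °C; then 0.5 M HCl to pH 4, 0 °C
Reagents that add atoms: lithium hydroxide, [Li+].[OH-]
Why: Saponification of the methyl ester by acyl–oxygen cleavage, as is usual for β-aryloxyacrylates before chromone ring closure; methanol is left out so that no alkoxide can exchange the aryloxy group, and the mild acidification avoids hydrolysis of the enol ether.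

**Step 11**
Reactants: 16 (E)-3-(3,5-bis(benzyloxy)-2-{(1R)-1-[4-(benzyloxy)-3-methoxyphenyl]prop-2-en-1-yl}phenoxy)-2-(benzyloxy)-3-phenylprop-2-enoic acid
Product: 19 3,5,7-tris(benzyloxy)-8-{(1R)-1-[4-(benzyloxy)-3-methoxyphenyl]prop-2-en-1-yl}-2-phenyl-4H-chromen-4-one, via acid chloride 17 (not isolated), via acyl triflate 18 (not isolated)
Conditions: 1-chloro-N,N,2-trimethylprop-1-en-1-amine, CH2Cl2, 0 °C to rt; then AgOTf, 2,6-di-tert-butyl-4-methylpyridine, CH2Cl2 (0.01 M), −40 to 0 °C
Reagents that add atoms: none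
Why: The chloroenamine converts acid 16 under neutral conditions into acid chloride 17, AgOTf abstracts chloride to give acyl triflate 18 and from it an acylium ion with ketene–oxocarbenium character, which is attacked by C4a of ring A; loss of the C4a proton to the hindered pyridine rearomatises ring A and leaves the 4-pyranone. This is a Friedel–Crafts acylation of the kind long used to close chromones and flavones from β-aryloxyacrylic acid derivatives, run here through a silver-generated acyl triflate instead of a protic acid. Ring C closes in a 6-exo-dig sense, the arene carbon adding to the digonal acylium carbon that the cis-disposed vinyl ether holds six atoms away. No stereocentre is formed, and the existing R diarylmethine centre should be untouched because no free acid is present that could protonate ring A at C8 or the vinyl group. The selectivity needed is attack at C4a only: it is the sole free carbon ortho to O1 (C8 is substituted), it is activated by the ortho 5-benzyloxy and para 7-benzyloxy groups, and C6, the 2-phenyl ring and the guaiacyl ring cannot reach the acylium carbon without a bridged or medium ring, while high dilution disfavours intermolecular acylation. Any fraction with the aryloxy group trans to the acyl group should converge, since the acylium ion can rotate about the C2–C3 bond in its oxocarbenium form.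

**Step 12**
Reactants: 19 3,5,7-tris(benzyloxy)-8-{(1R)-1-[4-(benzyloxy)-3-methoxyphenyl]prop-2-en-1-yl}-2-phenyl-4H-chromen-4-one
Product: 20 3,5,7-trihydroxy-8-[(1R)-1-(4-hydroxy-3-methoxyphenyl)prop-2-en-1-yl]-2-phenyl-4H-chromen-4-one (CNP0417789.1)
Conditions: BCl3, pentamethylbenzene, CH2Cl2, −78 °C; MeOH quench
Reagents that add atoms: none
Why: Lewis acid debenzylation with a non-basic cation scavenger: BCl3 ionises the four benzyl ethers at low temperature and pentamethylbenzene traps the benzyl cations by Friedel–Crafts alkylation, so that neither the vinyl group nor the electron-rich rings are benzylated, while the aryl methyl ether and the stereocentre should survive at −78 °C.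

**Compound list**

1 | 4-iodo-2-methoxyphenol | COc1cc(I)ccc1O | starting material
2 | 1-(benzyloxy)-4-iodo-2-methoxybenzene | COc1cc(I)ccc1OCc1ccccc1 | intermediate
3 | (R)-but-3-yn-2-ol | C[C@@H](O)C#C | starting material
4 | (R)-4-[4-(benzyloxy)-3-methoxyphenyl]but-3-yn-2-ol | C[C@@H](O)C#Cc1ccc(OCc2ccccc2)c(OC)c1 | intermediate
5 | 3,5-bis(benzyloxy)phenol | Oc1cc(OCc2ccccc2)cc(OCc2ccccc2)c1 | starting material
6 | 1,3-bis(benzyloxy)-5-({(2S)-4-[4-(benzyloxy)-3-methoxyphenyl]but-3-yn-2-yl}oxy)benzene | C[C@H](Oc1cc(OCc2ccccc2)cc(OCc2ccccc2)c1)C#Cc1ccc(OCc2ccccc2)c(OC)c1 | intermediate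
7 | 1,3-bis(benzyloxy)-5-({(2S,3Z)-4-[4-(benzyloxy)-3-methoxyphenyl]but-3-en-2-yl}oxy)benzene | C[C@H](Oc1cc(OCc2ccccc2)cc(OCc2ccccc2)c1)/C=C\c1ccc(OCc2ccccc2)c(OC)c1 | intermediate
8 | (6R)-3,5-bis(benzyloxy)-6-{(1S,2E)-1-[4-(benzyloxy)-3-methoxyphenyl]but-2-en-1-yl}cyclohexa-2,4-dien-1-one (ortho-dienone) | O=C1C=C(OCc2ccccc2)C=C(OCc2ccccc2)[C@H]1[C@@H](c1ccc(OCc2ccccc2)c(OC)c1)/C=C/C | intermediate (not isolated)
9 | 3,5-bis(benzyloxy)-2-{(1R,2E)-1-[4-(benzyloxy)-3-methoxyphenyl]but-2-en-1-yl}phenol | C/C=C/[C@H](c1ccc(OCc2ccccc2)c(OC)c1)c1c(O)cc(OCc2ccccc2)cc1OCc1ccccc1 | intermediate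
10 | 3,5-bis(benzyloxy)-2-{(1R)-1-[4-(benzyloxy)-3-methoxyphenyl]prop-2-en-1-yl}phenol | C=C[C@H](c1ccc(OCc2ccccc2)c(OC)c1)c1c(O)cc(OCc2ccccc2)cc1OCc1ccccc1 | intermediate
11 | methyl 2-(benzyloxy)acetate | COC(=O)COCc1ccccc1 | starting material
12 | benzoyl chloride | O=C(Cl)c1ccccc1 | starting material
13 | methyl 2-(benzyloxy)-3-oxo-3-phenylpropanoate (racemic) | COC(=O)C(OCc1ccccc1)C(=O)c1ccccc1 | intermediate
14 | methyl (E)-2-(benzyloxy)-3-phenyl-3-{[(trifluoromethyl)sulfonyl]oxy}prop-2-enoate | COC(=O)/C(OCc1ccccc1)=C(\OS(=O)(=O)C(F)(F)F)c1ccccc1 | intermediate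
15 | methyl (E)-3-(3,5-bis(benzyloxy)-2-{(1R)-1-[4-(benzyloxy)-3-methoxyphenyl]prop-2-en-1-yl}phenoxy)-2-(benzyloxy)-3-phenylprop-2-enoate | C=C[C@H](c1ccc(OCc2ccccc2)c(OC)c1)c1c(OCc2ccccc2)cc(OCc2ccccc2)cc1O/C(c1ccccc1)=C(/OCc1ccccc1)C(=O)OC | intermediate
16 | (E)-3-(3,5-bis(benzyloxy)-2-{(1R)-1-[4-(benzyloxy)-3-methoxyphenyl]prop-2-en-1-yl}phenoxy)-2-(benzyloxy)-3-phenylprop-2-enoic acid | C=C[C@H](c1ccc(OCc2ccccc2)c(OC)c1)c1c(OCc2ccccc2)cc(OCc2ccccc2)cc1O/C(c1ccccc1)=C(/OCc1ccccc1)C(=O)O | intermediate
17 | (E)-3-(3,5-bis(benzyloxy)-2-{(1R)-1-[4-(benzyloxy)-3-methoxyphenyl]prop-2-en-1-yl}phenoxy)-2-(benzyloxy)-3-phenylprop-2-enoyl chloride | C=C[C@H](c1ccc(OCc2ccccc2)c(OC)c1)c1c(OCc2ccccc2)cc(OCc2ccccc2)cc1O/C(c1ccccc1)=C(/OCc1ccccc1)C(=O)Cl | intermediate (not isolated)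
18 | mixed anhydride of acid 16 with trifluoromethanesulfonic acid (acyl triflate) | C=C[C@H](c1ccc(OCc2ccccc2)c(OC)c1)c1c(OCc2ccccc2)cc(OCc2ccccc2)cc1O/C(c1ccccc1)=C(/OCc1ccccc1)C(=O)OS(=O)(=O)C(F)(F)F | intermediate (not isolated)
19 | 3,5,7-tris(benzyloxy)-8-{(1R)-1-[4-(benzyloxy)-3-methoxyphenyl]prop-2-en-1-yl}-2-phenyl-4H-chromen-4-one | C=C[C@H](c1ccc(OCc2ccccc2)c(OC)c1)c1c(OCc2ccccc2)cc(OCc2ccccc2)c2c(=O)c(OCc3ccccc3)c(-c3ccccc3)oc12 | intermediate
20 | 3,5,7-trihydroxy-8-[(1R)-1-(4-hydroxy-3-methoxyphenyl)prop-2-en-1-yl]-2-phenyl-4H-chromen-4-one | C=C[C@H](c1ccc(O)c(OC)c1)c1c(O)cc(O)c2c(=O)c(O)c(-c3ccccc3)oc12 | target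

**Step count.** Total: 12 steps. Longest linear sequence: 10 steps (steps 1–6 and 9–12); steps 7 and 8 form the two-step side branch to enol triflate 14.

**Steps most likely to fail**

Step 11 (ring closure). The acyl triflate may be consumed by intermolecular acylation of the free C6 position of another molecule, or benzyl ethers may be lost and ring A protodealkylated at C8 if acid builds up before the ring closes. The fallback sets out from 10 and returns at 19; it builds ring C in the opposite order, the C4–C4a bond first as an aryl ketone and the O1–C2 bond last. Phenol 10 would be C-acylated ortho to the hydroxyl with benzyloxyacetyl chloride and BF3·OEt2 (chelation-directed Friedel–Crafts/Fries acylation) to give the 2-hydroxyaryl ketone F1. O-Benzoylation with 12 (pyridine, DMAP) would give the benzoate F2. Baker–Venkataraman rearrangement (LiN(SiMe3)2, THF, −20 °C to rt) would give the 1,3-diketone F3, and cyclodehydration (cat. TsOH, toluene, 60 °C) would close the pyranone to 19.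

Step 9 (O-vinylation). The phenoxide may attack sulfur of the enol triflate (sulfonyl transfer) instead of carbon, or addition to the hindered, donor-substituted β-carbon may be too slow. The fallback sets out from 10 and returns at 15; it makes the C–O bond by SN2 at an sp3 carbon and forms the enol ether afterwards. Commercial methyl 2-oxo-3-phenylpropanoate would be brominated (Br2, CH2Cl2) to methyl 3-bromo-2-oxo-3-phenylpropanoate F4. Phenol 10 would be alkylated with it (K2CO3, acetone, rt) to the aryloxy keto ester F5. O-Benzylation of its cesium enolate (BnBr, Cs2CO3, DMF) should give 15, because the enolate is expected to place the phenyl group cis to the enolate oxygen as in arylpyruvate enols, and C-alkylation at the fully substituted carbon is hindered.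

Step 5 (Claisen rearrangement). At 170 °C the allylic C–O bond may break heterolytically into an ion pair stabilised by the alkoxyaryl group, which would erode the chirality transfer, give 1,3-shifted products or lead to elimination to the diene. The fallback sets out from 5 and returns at 10; it sets the stereocentre by catalyst-controlled conjugate addition. Phenol 5 and ethyl propiolate (Pd2(dba)3·CHCl3, NaOAc, HCO2H, rt; hydroarylation and lactonisation) would give 5,7-bis(benzyloxy)coumarin F6. Rhodium-catalysed asymmetric 1,4-addition of commercial [4-(benzyloxy)-3-methoxyphenyl]boronic acid (Rh(acac)(C2H4)2, (R)-SEGPHOS or whichever ligand enantiomer delivers the R lactone, dioxane/H2O, 60 °C) would give the (R)-4-arylchroman-2-one F7. Ring opening with dimethylamine (THF, rt) would give the phenol amide F8, and LiAlH4 (THF, reflux) the amine F9. Oxidation with H2O2 (MeOH) would give the N-oxide F10, whose Cope elimination (toluene, 110 °C) would give 10; this sequence has no leaving group that the free phenol could displace to form a chroman.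

**Further compounds**

F1 | step 11 | 1-(4,6-bis(benzyloxy)-3-{(1R)-1-[4-(benzyloxy)-3-methoxyphenyl]prop-2-en-1-yl}-2-hydroxyphenyl)-2-(benzyloxy)ethan-1-one | C=C[C@H](c1ccc(OCc2ccccc2)c(OC)c1)c1c(OCc2ccccc2)cc(OCc2ccccc2)c(C(=O)COCc2ccccc2)c1O
F2 | step 11 | 3,5-bis(benzyloxy)-2-[(benzyloxy)acetyl]-6-{(1R)-1-[4-(benzyloxy)-3-methoxyphenyl]prop-2-en-1-yl}phenyl benzoate | C=C[C@H](c1ccc(OCc2ccccc2)c(OC)c1)c1c(OCc2ccccc2)cc(OCc2ccccc2)c(C(=O)COCc2ccccc2)c1OC(=O)c1ccccc1
F3 | step 11 | 1-(4,6-bis(benzyloxy)-3-{(1R)-1-[4-(benzyloxy)-3-methoxyphenyl]prop-2-en-1-yl}-2-hydroxyphenyl)-2-(benzyloxy)-3-phenylpropane-1,3-dione (labile α-carbon, mixture of epimers and enol forms) | C=C[C@H](c1ccc(OCc2ccccc2)c(OC)c1)c1c(OCc2ccccc2)cc(OCc2ccccc2)c(C(=O)C(OCc2ccccc2)C(=O)c2ccccc2)c1O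
F4 | step 9 | methyl 3-bromo-2-oxo-3-phenylpropanoate (racemic) | COC(=O)C(=O)C(Br)c1ccccc1
F5 | step 9 | methyl 3-(3,5-bis(benzyloxy)-2-{(1R)-1-[4-(benzyloxy)-3-methoxyphenyl]prop-2-en-1-yl}phenoxy)-2-oxo-3-phenylpropanoate (epimers at C3, enolisable) | C=C[C@H](c1ccc(OCc2ccccc2)c(OC)c1)c1c(OCc2ccccc2)cc(OCc2ccccc2)cc1OC(c1ccccc1)C(=O)C(=O)OC
F6 | step 5 | 5,7-bis(benzyloxy)-2H-chromen-2-one | O=c1ccc2c(OCc3ccccc3)cc(OCc3ccccc3)cc2o1
F7 | step 5 | (4R)-5,7-bis(benzyloxy)-4-[4-(benzyloxy)-3-methoxyphenyl]chroman-2-one | O=C1C[C@H](c2ccc(OCc3ccccc3)c(OC)c2)c2c(OCc3ccccc3)cc(OCc3ccccc3)cc2O1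
F8 | step 5 | (3R)-3-[2,4-bis(benzyloxy)-6-hydroxyphenyl]-3-[4-(benzyloxy)-3-methoxyphenyl]-N,N-dimethylpropanamide | CN(C)C(=O)C[C@H](c1ccc(OCc2ccccc2)c(OC)c1)c1c(O)cc(OCc2ccccc2)cc1OCc1ccccc1
F9 | step 5 | 3,5-bis(benzyloxy)-2-{(1R)-1-[4-(benzyloxy)-3-methoxyphenyl]-3-(dimethylamino)propyl}phenol | CN(C)CC[C@H](c1ccc(OCc2ccccc2)c(OC)c1)c1c(O)cc(OCc2ccccc2)cc1OCc1ccccc1
F10 | step 5 | (3R)-3-[2,4-bis(benzyloxy)-6-hydroxyphenyl]-3-[4-(benzyloxy)-3-methoxyphenyl]-N,N-dimethylpropan-1-amine N-oxide | C[N+](C)([O-])CC[C@H](c1ccc(OCc2ccccc2)c(OC)c1)c1c(O)cc(OCc2ccccc2)cc1OCc1ccccc1
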